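At the time of reading, 2.0 min, I booked the substrate charged to this flask on four lines of a ledger: still substrate, mono adduct, double product, or a shortfall that the readings did not show.

in all of them: substrate 10 mM

| charge | coupling partner | remark | time |
|---|---|---|---|
| green | 13 mM | run made earlier |  |
| grey | 30 mM | run made earlier |  |
| flask | 20.0 mM |  | 2.0 min |

| run | time / s | double product / % | mono adduct / % | substrate / % |
|---|---|---|---|---|
| green | 10.0 | 2.0 | 24.5 | 73.1 |
| green | 12.0 | 2.2 | 28.1 | 69.5 |
| green | 20.0 | 4.9 | 37.5 | 57.2 |
| green | 40.0 | 10.9 | 49.1 | 38.7 |
| green | 60.0 | 15.5 | 52.3 | 30.1 |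
| green | 90.0 | 21.2 | 53.0 | 22.2 |
| grey | 10.0 | 7.0 | 43.5 | 48.3 |
| grey | 20.0 | 18.5 | 53.3 | 26.8 |
| grey | 30.0 | 26.5 | 52.5 | 15.8 |
| grey | 50.0 | 41.2 | 45.1 | 6.1 |
| grey | 80.0 | 56.8 | 31.9 | 1.4 |
| grey | 90.0 | 60.8 | 28.5 | 1.9 |

(readings scatter by 0.5 percentage points)

1. equivalents of coupling partner to substrate, everything else as given, that leave most double product at 2.0 min
2. the amount of double product then, in percent of the substrate charged
3. the amount of double product with the amounts as given



Substrate becomes mono adduct, and mono adduct becomes double product, each by taking up one coupling partner, so I expected c(coupling partner) to scale both steps and to cancel when they are compared at one moment. I therefore took S, the selectivity factor, as c(mono adduct)/c(substrate) at the point where mono adduct stops rising, so that S·c(substrate)/c(mono adduct) is the make-to-spend ratio of mono adduct. In the green run mono adduct had nearly stopped at 90.0 s, which gave a reading of S = 2.39, and the grey run's readings put its peak of mono adduct between 20.0 s and 30.0 s, where the same quotient went from 1.99 to 3.32.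

Over the grey run's first 50.0 s the ratio drifted down as substrate went. The ledger line I chose was the grey run's reading at 50.0 s, with substrate 6.1%, mono adduct 45.1% and double product 41.2%, where the ratio was 0.323, so as my own estimate I committed to about 41.2% for this flask if its substrate fell that far.

The forecast differed, with 44% for this flask and 78% at 6 equiv, while calling “any optimum is broad and poorly located”.

The flask gave 48.7%, and the best charge was 4.26 equiv, with 76.6%.

    coupling partner + double product ⇌ tris adduct + by-product (K = 0.230, k = 0.820 M⁻¹ s⁻¹)
    coupling partner + mono adduct → double product + by-product (k = 1.10 M⁻¹ s⁻¹)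
    substrate + coupling partner → mono adduct + by-product (k = 2.70 M⁻¹ s⁻¹)

At 2.0 min this flask held substrate 5.35% and mono adduct 42.2%, so S gave a ratio of 0.303, and mono adduct was being spent faster than it was made. The same flask read at 50 s held substrate 17.9%, mono adduct 53.5% and double product 25.4%. There S gave 0.800, already below one, so mono adduct had begun to fall, and at 1.00 min it stood at 52.3%.

(The numbers in the tables come from a simulation for an exercise, and the scatter is random.)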